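**Retrosynthetic overview**

- Last step: removal of four O-benzyl groups and one O-acetyl group from the fully assembled biflavanone; no stereocentre is touched.
- Key disconnection: the bond between C3 of the 4-hydroxyphenyl flavanone (unit 1) and C8 of the 4-methoxyphenyl flavanone (unit 2). C3, normally an enolate carbon, is made electrophilic as an enolonium (O-bound trivalent-iodine enolate of the silyl enol ether) and is attacked by the nucleophilic C8 of the complete (2S)-flavanone; the C2 aryl group steers the new C3 centre trans.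
- Both flavanones come from one chromone, 5,7-bis(benzyloxy)chromone, by rhodium-catalysed asymmetric 1,4-arylation with the two antipodes of one ligand (2R for unit 1, 2S for unit 2).
- Ring order: both benzopyranone bicycles are bought preformed (5,7-dihydroxychromone); the two pendant aryl rings are attached next; no ring is formed in or after the key step.

Assumption: the rhodium catalyst follows the usual facial model (R ligand gives 2R); if the first run shows the opposite sense, the two ligand antipodes are exchanged between steps 2 and 3.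

**Route**

Step 1
Reactants: 1 5,7-dihydroxy-4H-chromen-4-one
Product: 2 5,7-bis(benzyloxy)-4H-chromen-4-one
Conditions: BnBr (2.6 equiv), K2CO3 (4 equiv), KI (cat.), DMF, 60 °C
Reagents that add atoms: benzyl bromide, BrCc1ccccc1
Why: Williamson ether synthesis; the acidic 7-OH reacts first and the chelated 5-OH follows on warming with iodide catalysis; no stereocentre is formed.

Step 2
Reactants: 2 5,7-bis(benzyloxy)-4H-chromen-4-one; 3 (4-acetoxyphenyl)boronic acid
Product: 4 4-[(2R)-5,7-bis(benzyloxy)-4-oxochroman-2-yl]phenyl acetate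
Conditions: [Rh(OH)(cod)]2 (1.5 mol %), (R)-MeO-F12-BIPHEP [(R)-6,6'-dimethoxy-2,2'-bis{bis(3,4,5-trifluorophenyl)phosphino}biphenyl] (3.3 mol %), 3 (3 equiv), toluene/H2O 10:1, 40 °C
Reagents that add atoms: none
Why: Hayashi–Miyaura asymmetric 1,4-addition; the aryl-rhodium species adds across C2=C3 on the face fixed by the electron-poor bisphosphine and water protonates the rhodium enolate, so C2 (R) is set by the ligand, while the near-neutral medium spares the acetate and avoids retro-oxa-Michael racemisation.

Step 3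
Reactants: 2 5,7-bis(benzyloxy)-4H-chromen-4-one; 5 (4-methoxyphenyl)boronic acid
Product: 6 (2S)-5,7-bis(benzyloxy)-2-(4-methoxyphenyl)chroman-4-one
Conditions: [Rh(OH)(cod)]2 (1.5 mol %), (S)-MeO-F12-BIPHEP (3.3 mol %), 5 (3 equiv), toluene/H2O 10:1, 40 °C
Reagents that add atoms: none
Why: the same Hayashi–Miyaura 1,4-addition with the ligand antipode delivers the aryl group to the opposite face, setting C2 as (S).

Step 4
Reactants: 4 4-[(2R)-5,7-bis(benzyloxy)-4-oxochroman-2-yl]phenyl acetate
Product: 7 4-[(2R)-5,7-bis(benzyloxy)-4-(trimethylsilyloxy)-2H-chromen-2-yl]phenyl acetate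
Conditions: TMSOTf (1.3 equiv), Et3N (2 equiv), CH2Cl2, 0 °C; concentrate, triturate with dry pentane, filter, use crude
Reagents that add atoms: trimethylsilyl trifluoromethanesulfonate, C[Si](C)(C)OS(=O)(=O)C(F)(F)F
Why: soft enolisation (silyl enol ether formation) silylates the carbonyl oxygen before C3 is deprotonated, so no free enolate forms that could open the ring to a chalcone; C2 is untouched and the ketone reacts ahead of the aryl acetate.

Step 5
Reactants: 7 4-[(2R)-5,7-bis(benzyloxy)-4-(trimethylsilyloxy)-2H-chromen-2-yl]phenyl acetate; 6 (2S)-5,7-bis(benzyloxy)-2-(4-methoxyphenyl)chroman-4-one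
Product: 9 4-[(2R,3S)-5,7-bis(benzyloxy)-3-[(2S)-5,7-bis(benzyloxy)-2-(4-methoxyphenyl)-4-oxochroman-8-yl]-4-oxochroman-2-yl]phenyl acetate, via enolonium iodane 8 (not isolated)
Conditions: PhI(OH)OTs (1.0 equiv), BF3·OEt2 (1.5 equiv), CH2Cl2, −78 °C, add 7, 5 min; then 6 (1.5 equiv, excess recovered), −78 → −40 °C; aq. NaHCO3
Reagents that add atoms: none
Why: Proposed new method: Koser's reagent with BF3 converts 7 into the O-bound trivalent-iodine enolate 8, in which C3 is electrophilic; C8 of 6 (para to the 5-benzyloxy group, ortho to the 7-benzyloxy group and the ring oxygen, less hindered than C6 between two benzyloxy groups) attacks C3 in an SN2'-type Friedel–Crafts alkylation anti to the C2 aryl group with loss of PhI, giving the 2,3-trans product (3S), which is also the thermodynamic epimer at the enolisable C3; the acetoxy group makes the unit 1 aryl ring a poorer migrating group against the 2→3 aryl shift (isoflavone pathway) and the base-free medium at −78 °C disfavours dehydrogenation to the flavone; the closest known reaction type is the α-arylation of ketone silyl enol ethers with indoles and other electron-rich arenes through preformed enolonium species (Koser's reagent, BF3·OEt2, −78 °C).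

Step 6
Reactants: 9 4-[(2R,3S)-5,7-bis(benzyloxy)-3-[(2S)-5,7-bis(benzyloxy)-2-(4-methoxyphenyl)-4-oxochroman-8-yl]-4-oxochroman-2-yl]phenyl acetate
Product: 11 (2R,3S)-5,7-dihydroxy-3-[(2S)-5,7-dihydroxy-2-(4-methoxyphenyl)-4-oxochroman-8-yl]-2-(4-hydroxyphenyl)chroman-4-one, via tetraphenol monoacetate 10 (not isolated)
Conditions: H2 (1 atm), 10% Pd/C, THF/MeOH 1:1, rt; filter; then 1.25 M HCl in MeOH, 40 °C
Reagents that add atoms: none
Why: neutral hydrogenolysis of the aryl benzyl ethers leaves the flavanone ketones and the aryl methyl ether intact, and acid-catalysed transesterification (methanolysis) then removes the aryl acetate; no base is used, so C2 of either unit cannot epimerise through a chalcone and C3 stays in its thermodynamic trans arrangement.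

**Compound list**

1 | 5,7-dihydroxy-4H-chromen-4-one | O=c1ccoc2cc(O)cc(O)c12 | starting material
2 | 5,7-bis(benzyloxy)-4H-chromen-4-one | O=c1ccoc2cc(OCc3ccccc3)cc(OCc3ccccc3)c12 | intermediate
3 | (4-acetoxyphenyl)boronic acid | CC(=O)Oc1ccc(B(O)O)cc1 | starting material
4 | 4-[(2R)-5,7-bis(benzyloxy)-4-oxochroman-2-yl]phenyl acetate | CC(=O)Oc1ccc([C@H]2CC(=O)c3c(OCc4ccccc4)cc(OCc4ccccc4)cc3O2)cc1 | intermediate
5 | (4-methoxyphenyl)boronic acid | COc1ccc(B(O)O)cc1 | starting material
6 | (2S)-5,7-bis(benzyloxy)-2-(4-methoxyphenyl)chroman-4-one | COc1ccc([C@@H]2CC(=O)c3c(OCc4ccccc4)cc(OCc4ccccc4)cc3O2)cc1 | intermediate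
7 | 4-[(2R)-5,7-bis(benzyloxy)-4-(trimethylsilyloxy)-2H-chromen-2-yl]phenyl acetate | CC(=O)Oc1ccc([C@H]2C=C(O[Si](C)(C)C)c3c(OCc4ccccc4)cc(OCc4ccccc4)cc3O2)cc1 | intermediate
8 | 4-[(2R)-5,7-bis(benzyloxy)-4-{[phenyl(tosyloxy)iodanyl]oxy}-2H-chromen-2-yl]phenyl acetate (BF3-activated O-bound trivalent-iodine enolate, enolonium) | CC(=O)Oc1ccc([C@H]2C=C(OI(c3ccccc3)OS(=O)(=O)c3ccc(C)cc3)c3c(OCc4ccccc4)cc(OCc4ccccc4)cc3O2)cc1 | intermediate
9 | 4-[(2R,3S)-5,7-bis(benzyloxy)-3-[(2S)-5,7-bis(benzyloxy)-2-(4-methoxyphenyl)-4-oxochroman-8-yl]-4-oxochroman-2-yl]phenyl acetate | COc1ccc([C@@H]2CC(=O)c3c(OCc4ccccc4)cc(OCc4ccccc4)c([C@@H]4C(=O)c5c(OCc6ccccc6)cc(OCc6ccccc6)cc5O[C@H]4c4ccc(OC(C)=O)cc4)c3O2)cc1 | intermediate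
10 | 4-[(2R,3S)-3-[(2S)-5,7-dihydroxy-2-(4-methoxyphenyl)-4-oxochroman-8-yl]-5,7-dihydroxy-4-oxochroman-2-yl]phenyl acetate | COc1ccc([C@@H]2CC(=O)c3c(O)cc(O)c([C@@H]4C(=O)c5c(O)cc(O)cc5O[C@H]4c4ccc(OC(C)=O)cc4)c3O2)cc1 | intermediate
11 | (2R,3S)-5,7-dihydroxy-3-[(2S)-5,7-dihydroxy-2-(4-methoxyphenyl)-4-oxochroman-8-yl]-2-(4-hydroxyphenyl)chroman-4-one (CNP0140544.1) | COc1ccc([C@@H]2CC(=O)c3c(O)cc(O)c([C@@H]4C(=O)c5c(O)cc(O)cc5O[C@H]4c4ccc(O)cc4)c3O2)cc1 | target

**Step count**

Total: 6 steps. Longest linear sequence: 5 steps (steps 1, 2, 4, 5, 6); step 3 is the convergent branch.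

**Three steps most likely to fail**

Step 5 is the riskiest. The enolonium 8 may lose its C2 aryl group to C3 (isoflavone) or eliminate to the flavone before 6 attacks. Compound 6 may also react at C6 instead of C8, or be oxidised by residual iodane. The fallback sets out from 7 and comes back at 9. Compound 7 is brominated with N-bromosuccinimide (THF, −78 °C) to the trans bromoketone 4-[(2S,3S)-5,7-bis(benzyloxy)-3-bromo-4-oxochroman-2-yl]phenyl acetate F1. F1 and 6 are then joined by visible-light photoredox catalysis (Ir(ppy)3, 2,6-lutidine, MeCN, blue LEDs, rt). The electrophilic α-keto radical, the one-electron form of the same reversed-polarity C3, adds to C8 of 6. Oxidation and deprotonation of the cyclohexadienyl radical give 9, and the enolisable C3 settles trans. No cation is formed at C3, so the aryl shift is shut off.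

Step 4 is next. Base may open the pyranone ring to the chalcone and so racemise C2, the acetate may be silylated, and the trimethylsilyl enol ether is easily hydrolysed. The fallback sets out from 2, comes back at 7 and bypasses 4. Commercial 4-iodophenyl acetate (CC(=O)Oc1ccc(I)cc1) is converted with Zn dust and LiCl in THF into (4-acetoxyphenyl)zinc iodide F2. F2 is added to 2 with [RhCl((R)-binap)]2 as catalyst in the presence of Me3SiCl (THF, 20 °C). The enolate produced by the asymmetric 1,4-addition is silylated on oxygen as it forms, so 7 is obtained directly with C2 set in the same operation and no flavanone is ever enolised.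

Step 2 is third; step 3 is the same reaction and shares the risk. The electron-rich 5,7-dialkoxychromone may react slowly or with low enantiomeric excess. The fallback sets out from 2 and 3 and comes back at 4. An achiral catalyst (Pd(OCOCF3)2, 2,2'-bipyridine, THF/aqueous AcOH, 60 °C) gives the racemic flavanone rac-4-[5,7-bis(benzyloxy)-4-oxochroman-2-yl]phenyl acetate F3. F3 is resolved kinetically by Noyori–Ikariya asymmetric transfer hydrogenation (RuCl(p-cymene)[(S,S)-TsDPEN], HCO2H/Et3N, EtOAc, rt, stopped near 55% conversion). The (2S)-ketone is reduced to the cis alcohol 4-[(2S,4S)-5,7-bis(benzyloxy)-4-hydroxychroman-2-yl]phenyl acetate F4. The unreacted (2R)-ketone 4 is separated by chromatography, with a maximum yield of 50%.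

**Further compounds**

F1 | step 5 | 4-[(2S,3S)-5,7-bis(benzyloxy)-3-bromo-4-oxochroman-2-yl]phenyl acetate | Br[C@@H]1C(=O)c2c(OCc3ccccc3)cc(OCc3ccccc3)cc2O[C@H]1c1ccc(OC(C)=O)cc1
F2 | step 4 | (4-acetoxyphenyl)zinc iodide | CC(=O)Oc1ccc([Zn]I)cc1
F3 | step 2 | rac-4-[5,7-bis(benzyloxy)-4-oxochroman-2-yl]phenyl acetate | CC(=O)Oc1ccc(C2CC(=O)c3c(OCc4ccccc4)cc(OCc4ccccc4)cc3O2)cc1
F4 | step 2 | 4-[(2S,4S)-5,7-bis(benzyloxy)-4-hydroxychroman-2-yl]phenyl acetate | CC(=O)Oc1ccc([C@@H]2C[C@H](O)c3c(OCc4ccccc4)cc(OCc4ccccc4)cc3O2)cc1
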